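**Retrosynthetic overview**
1. Last bond: C1''–C(syncarpic), made by light-triggered release of an o-quinone methide at C8 of (2R)-5,7-dihydroxy-6-methylflavanone and Michael capture by syncarpic acid. The C8–C1'' bond comes from a boron-templated ortho-hydroxyalkylation with isovaleraldehyde in the same pot.
2. Pyranone ring: C4–C4a by intramolecular Friedel–Crafts acylation of an (R)-3-aryloxy-3-phenylpropanoic acid. O1–C2 by Mitsunobu inversion of ethyl (S)-3-hydroxy-3-phenylpropanoate, the only bought stereocentre, which then steers C1''.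
3. Phenol partner: C–H borylation/oxidation of bis-silylated 2-methylresorcinol puts the future O1 para to the C-methyl, so only the 6-methyl flavanone can form.
4. Ring order: aromatic A ring (bought), then pyranone ring (step 5), then the bought syncarpic ring attached last (step 6).

Assumption: syncarpic acid and ethyl (S)-3-hydroxy-3-phenylpropanoate are catalogue compounds; flavanone numbering is used, C1'' is the benzylic CH, and the target is (2R,1''S) by CIP.

**Step 1**
Reactants: 1 2-methylresorcinol
Product: 2 2,6-bis(triisopropylsilyloxy)toluene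
Conditions: TIPSCl (2.3 equiv), imidazole, DMF, 40 °C
Reagents that add atoms: chlorotriisopropylsilane, CC(C)[Si](Cl)(C(C)C)C(C)C
Why: Standard phenol O-silylation; the bulky TIPS ethers survive steps 2–5 and shield the two C–H bonds ortho to them in step 2.

**Step 2**
Reactants: 2 2,6-bis(triisopropylsilyloxy)toluene
Product: 4 3,5-bis(triisopropylsilyloxy)-4-methylphenol, via aryl pinacol boronate 3 (not isolated)
Conditions: B2pin2 (1.0 equiv), [Ir(OMe)(cod)]2 (1.5 mol%), dtbpy (3 mol%), THF, 80 °C; then Oxone, acetone–H2O, 0 °C to rt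
Reagents that add atoms: Oxone (potassium peroxymonosulfate, supplies the phenol O), [K+].[O-]S(=O)(=O)OO
Why: Sterically controlled Ir-catalysed aromatic C–H borylation hits the only C–H without an ortho substituent (para to CH3), and one-pot boronate oxidation gives the phenol whose oxygen becomes O1.

**Step 3**
Reactants: 4 3,5-bis(triisopropylsilyloxy)-4-methylphenol; 5 ethyl (S)-3-hydroxy-3-phenylpropanoate
Product: 6 ethyl (3R)-3-[3,5-bis(triisopropylsilyloxy)-4-methylphenoxy]-3-phenylpropanoate
Conditions: PPh3, DIAD (slow addition), toluene, 0 °C to rt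
Reagents that add atoms: none
Why: Mitsunobu etherification with SN2 inversion at the benzylic carbinol turns the bought (S)-alcohol into the (R)-aryl ether, which is C2 of the flavanone.

**Step 4**
Reactants: 6 ethyl (3R)-3-[3,5-bis(triisopropylsilyloxy)-4-methylphenoxy]-3-phenylpropanoate
Product: 7 (3R)-3-[3,5-bis(triisopropylsilyloxy)-4-methylphenoxy]-3-phenylpropanoic acid
Conditions: LiOH·H2O, THF–H2O, 0 °C to rt; 1 M HCl work-up
Reagents that add atoms: lithium hydroxide (hydroxide supplies the new acid O), [Li+].[OH-]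
Why: Ester saponification; the carboxylate formed resists β-elimination, the aryl TIPS ethers tolerate cold LiOH, and the stereocentre is not touched.

**Step 5**
Reactants: 7 (3R)-3-[3,5-bis(triisopropylsilyloxy)-4-methylphenoxy]-3-phenylpropanoic acid
Product: 10 (2R)-5,7-dihydroxy-6-methylflavanone, via mixed trifluoroacetic anhydride 8 (not isolated), via bis-TIPS flavanone 9 (not isolated)
Conditions: TFAA (2 equiv), CH2Cl2, 0 °C to rt; evaporate; HF·pyridine, THF, 0 °C to rt
Reagents that add atoms: none
Why: Intramolecular Friedel–Crafts acylation through the mixed anhydride closes the pyranone ring at either of the two equivalent positions ortho to the ether oxygen (one regioisomer, methyl ends at C6), and acidic fluoride then removes both silyl groups without base, so C2 stays R.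

**Step 6**
Reactants: 10 (2R)-5,7-dihydroxy-6-methylflavanone; 11 isovaleraldehyde; 12 syncarpic acid
Product: 15 (2R)-5,7-dihydroxy-8-[(1S)-1-(2-hydroxy-3,3,5,5-tetramethyl-4,6-dioxocyclohex-1-en-1-yl)-3-methylbutyl]-6-methyl-2-phenylchroman-4-one, via benzodioxaborin 13 (not isolated), via o-quinone methide 14 (not isolated)
Conditions: i. 11 (1.5 equiv), PhB(OH)2 (1.5 equiv), EtCO2H (0.3 equiv), PhMe, reflux (Dean–Stark); evaporate; ii. 12 (2 equiv), MeCN–H2O 20:1, hν (350 nm), −20 °C, Ar
Reagents that add atoms: none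
Why: Proposed new method: photochemical o-quinone methide release from a 4H-1,3,2-benzodioxaborin with C–C capture by a cyclic 1,3,5-trione; stage i is the known boronic-acid-templated ortho-hydroxyalkylation (Nagata reaction) at C8, the only free position ortho to 7-OH; in stage ii excitation of the aryl boronate (or its hydrolysed o-hydroxybenzyl alcohol form) causes excited-state proton transfer and benzylic C–O heterolysis with loss of PhB(OH)2 to give the (E)-o-quinone methide 14, which the syncarpic enol attacks at C1'' in a Michael addition; C1'' is set under substrate control from C2, because the isobutyl end should fold away from the pseudo-equatorial C2-phenyl and the nucleophile adds to the opposite face, which leads to 1''S (modest dr expected, about 2–3:1, epimer removed by chromatography); the low temperature and neutral medium protect C2 and suppress the thermal [1,5]-H shift of 14; closest known reactions are the photodehydration of o-hydroxybenzyl alcohols and photodeamination of phenolic Mannich salts to o-quinone methides, and the thermal generation of o-quinone methides from benzodioxaborins.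

**Compound list**
1 | 2-methylresorcinol (2-methylbenzene-1,3-diol) | Cc1c(O)cccc1O | starting material
2 | 2,6-bis(triisopropylsilyloxy)toluene | Cc1c(O[Si](C(C)C)(C(C)C)C(C)C)cccc1O[Si](C(C)C)(C(C)C)C(C)C | intermediate
3 | 2-[3,5-bis(triisopropylsilyloxy)-4-methylphenyl]-4,4,5,5-tetramethyl-1,3,2-dioxaborolane | Cc1c(O[Si](C(C)C)(C(C)C)C(C)C)cc(B2OC(C)(C)C(C)(C)O2)cc1O[Si](C(C)C)(C(C)C)C(C)C | intermediate (not isolated)
4 | 3,5-bis(triisopropylsilyloxy)-4-methylphenol | Cc1c(O[Si](C(C)C)(C(C)C)C(C)C)cc(O)cc1O[Si](C(C)C)(C(C)C)C(C)C | intermediate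
5 | ethyl (S)-3-hydroxy-3-phenylpropanoate | CCOC(=O)C[C@H](O)c1ccccc1 | starting material
6 | ethyl (3R)-3-[3,5-bis(triisopropylsilyloxy)-4-methylphenoxy]-3-phenylpropanoate | CCOC(=O)C[C@@H](Oc1cc(O[Si](C(C)C)(C(C)C)C(C)C)c(C)c(O[Si](C(C)C)(C(C)C)C(C)C)c1)c1ccccc1 | intermediate
7 | (3R)-3-[3,5-bis(triisopropylsilyloxy)-4-methylphenoxy]-3-phenylpropanoic acid | OC(=O)C[C@@H](Oc1cc(O[Si](C(C)C)(C(C)C)C(C)C)c(C)c(O[Si](C(C)C)(C(C)C)C(C)C)c1)c1ccccc1 | intermediate
8 | mixed anhydride of 7 with trifluoroacetic acid (3R) | O=C(C[C@@H](Oc1cc(O[Si](C(C)C)(C(C)C)C(C)C)c(C)c(O[Si](C(C)C)(C(C)C)C(C)C)c1)c1ccccc1)OC(=O)C(F)(F)F | intermediate (not isolated)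
9 | (2R)-6-methyl-2-phenyl-5,7-bis(triisopropylsilyloxy)chroman-4-one | Cc1c(O[Si](C(C)C)(C(C)C)C(C)C)c2c(cc1O[Si](C(C)C)(C(C)C)C(C)C)O[C@@H](c1ccccc1)CC2=O | intermediate (not isolated)
10 | (2R)-5,7-dihydroxy-6-methyl-2-phenylchroman-4-one ((R)-strobopinin) | Cc1c(O)c2c(cc1O)O[C@@H](c1ccccc1)CC2=O | intermediate
11 | isovaleraldehyde (3-methylbutanal) | CC(C)CC=O | starting material
12 | syncarpic acid (2,2,4,4-tetramethylcyclohexane-1,3,5-trione) | CC1(C)C(=O)CC(=O)C(C)(C)C1=O | starting material
13 | cyclic phenylboronate of (2R)-5,7-dihydroxy-8-(1-hydroxy-3-methylbutyl)-6-methylflavanone: a 4-isobutyl-2-phenyl-4H-1,3,2-dioxaborinine ring fused across O7–C7–C8, both C1'' epimers | Cc1c(O)c2c(c3c1OB(c1ccccc1)OC3CC(C)C)O[C@@H](c1ccccc1)CC2=O | intermediate (not isolated)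
14 | (2R,8E)-5-hydroxy-6-methyl-8-(3-methylbutylidene)-2-phenyl-2,3-dihydrochromene-4,7-dione (o-quinone methide) | CC1=C(O)C2=C(O[C@@H](c3ccccc3)CC2=O)/C(=C\CC(C)C)C1=O | intermediate (not isolated)
15 | (2R)-5,7-dihydroxy-8-[(1S)-1-(2-hydroxy-3,3,5,5-tetramethyl-4,6-dioxocyclohex-1-en-1-yl)-3-methylbutyl]-6-methyl-2-phenylchroman-4-one | Cc1c(O)c2c(c([C@H](CC(C)C)C3=C(O)C(C)(C)C(=O)C(C)(C)C3=O)c1O)O[C@@H](c1ccccc1)CC2=O | target

**Step count and risks**
Total steps: 6. Longest linear sequence: 6 (1 to 15; compounds 5, 11 and 12 are bought).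

Most likely to fail:

Step 6 (the proposed new photochemical step). The 5-OH···O=C4 hydrogen bond opens a fast excited-state proton-transfer decay that competes with o-quinone methide release, so the quantum yield may be low and irradiation long. The facial bias from C2 is remote, so the dr may be close to 1:1. Stage i at reflux must be checked by chiral HPLC for erosion at C2. If telescoping is the problem, 13 can be isolated by crystallisation first. Fallback with known chemistry, setting out from 10 and coming back at 15: thermal biomimetic Knoevenagel–Michael coupling. Condensation of 12 with 11 (pyrrolidine/AcOH cat., CH2Cl2, rt) gives 2-(3-methylbutylidene)-4,4,6,6-tetramethylcyclohexane-1,3,5-trione F1, used at once. Friedel–Crafts-type Michael addition of C8 of 10 to it (NaOAc, AcOH, rt) gives 15 together with its 1''R epimer (about 1:1), separated by preparative HPLC.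

Step 3 (Mitsunobu on a benzylic β-hydroxy ester). Elimination to ethyl cinnamate and partial loss of ee are possible. Fallback setting out from 4 and coming back at 7: Mitsunobu of 4 with (S)-3-chloro-1-phenylpropan-1-ol, which has no acidifying group and inverts cleanly, gives 5-[(1R)-3-chloro-1-phenylpropoxy]-2-methyl-1,3-bis(triisopropylsilyloxy)benzene F2. KOAc/NaI in DMF at 80 °C gives (3R)-3-[3,5-bis(triisopropylsilyloxy)-4-methylphenoxy]-3-phenylpropyl acetate F3. Cold LiOH gives (3R)-3-[3,5-bis(triisopropylsilyloxy)-4-methylphenoxy]-3-phenylpropan-1-ol F4. TEMPO/PhI(OAc)2 in MeCN–H2O oxidises the primary alcohol to acid 7.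

Step 5 (Friedel–Crafts ring closure). The acylation ortho to a bulky OTIPS group may be slow, and forcing acid could ionise or eliminate the benzylic ether. Fallback setting out from 4 and coming back at 10, closing the ring by a nitrile instead of an acid: Mitsunobu of 4 with (S)-3-hydroxy-3-phenylpropanenitrile gives (3R)-3-[3,5-bis(triisopropylsilyloxy)-4-methylphenoxy]-3-phenylpropanenitrile F5. HF·pyridine gives (3R)-3-(3,5-dihydroxy-4-methylphenoxy)-3-phenylpropanenitrile F6. Houben–Hoesch cyclisation (ZnCl2, HCl gas, Et2O, 0 °C) gives (2R)-5,7-dihydroxy-6-methyl-2-phenylchroman-4-iminium chloride F7. Warm water hydrolyses it to 10.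

**Further compounds**
F1 | step 6 | 2-(3-methylbutylidene)-4,4,6,6-tetramethylcyclohexane-1,3,5-trione | CC(C)CC=C1C(=O)C(C)(C)C(=O)C(C)(C)C1=O
F2 | step 3 | 5-[(1R)-3-chloro-1-phenylpropoxy]-2-methyl-1,3-bis(triisopropylsilyloxy)benzene | ClCC[C@@H](Oc1cc(O[Si](C(C)C)(C(C)C)C(C)C)c(C)c(O[Si](C(C)C)(C(C)C)C(C)C)c1)c1ccccc1
F3 | step 3 | (3R)-3-[3,5-bis(triisopropylsilyloxy)-4-methylphenoxy]-3-phenylpropyl acetate | CC(=O)OCC[C@@H](Oc1cc(O[Si](C(C)C)(C(C)C)C(C)C)c(C)c(O[Si](C(C)C)(C(C)C)C(C)C)c1)c1ccccc1
F4 | step 3 | (3R)-3-[3,5-bis(triisopropylsilyloxy)-4-methylphenoxy]-3-phenylpropan-1-ol | OCC[C@@H](Oc1cc(O[Si](C(C)C)(C(C)C)C(C)C)c(C)c(O[Si](C(C)C)(C(C)C)C(C)C)c1)c1ccccc1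
F5 | step 5 | (3R)-3-[3,5-bis(triisopropylsilyloxy)-4-methylphenoxy]-3-phenylpropanenitrile | N#CC[C@@H](Oc1cc(O[Si](C(C)C)(C(C)C)C(C)C)c(C)c(O[Si](C(C)C)(C(C)C)C(C)C)c1)c1ccccc1
F6 | step 5 | (3R)-3-(3,5-dihydroxy-4-methylphenoxy)-3-phenylpropanenitrile | N#CC[C@@H](Oc1cc(O)c(C)c(O)c1)c1ccccc1
F7 | step 5 | (2R)-5,7-dihydroxy-6-methyl-2-phenylchroman-4-iminium chloride | Cc1c(O)c2c(cc1O)O[C@@H](c1ccccc1)CC2=[NH2+].[Cl-]
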